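**Retrosynthetic overview**
1. Kanzonol Y ⇒ C-alpha–O bond (the only stereocentre). This is an enantioselective formal anti-Michael hydration of the (E)-diprenylchalcone, run on its tris-TBS ether: hydride goes to C-beta, electrophilic oxygen goes to C-alpha of a chiral copper enolate, and fluoride releases the product in the same flask.
2. Chalcone ⇒ C-alpha=C-beta bond, by Claisen–Schmidt condensation of 5-prenylresacetophenone with 4-hydroxy-3-prenylbenzaldehyde, both unprotected.
3. Prenylarenes ⇒ aryl–CH2 bonds, by direct C-prenylation of 2,4-dihydroxyacetophenone (Friedel–Crafts, C5) and of 4-hydroxybenzaldehyde (phenoxide ortho-alkylation).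
4. No ring is formed; rings A and B are bought as arenes.

Assumption: the SMILES descriptor reads as (R) at C-alpha (OH > C=O > CH2Ar > H); both hands of DTBM-SEGPHOS are equally available, and the one that leaves the Re face of the enolate open is assigned from the first run.

**Step 1**
Reactants: 1 4-hydroxybenzaldehyde; 2 prenyl bromide (1-bromo-3-methylbut-2-ene)
Product: 3 4-hydroxy-3-(3-methylbut-2-en-1-yl)benzaldehyde
Conditions: KOH (1.1 equiv), H2O, 25 °C, 24 h
Reagents that add atoms: none
Why: Ortho C-alkylation of an ambident phenoxide (SN2 at the primary allylic carbon): in water the phenoxide oxygen is tied up by hydrogen bonding so carbon attack competes, the para position is blocked by CHO, the two ortho positions are equivalent, and the neutral O-prenyl ether by-product is removed by base extraction.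

**Step 2**
Reactants: 4 2,4-dihydroxyacetophenone; 5 2-methylbut-3-en-2-ol
Product: 6 1-[2,4-dihydroxy-5-(3-methylbut-2-en-1-yl)phenyl]ethan-1-one
Conditions: BF3·OEt2 (0.3 equiv), dioxane, 25 °C, 2 h
Reagents that add atoms: none
Why: Friedel–Crafts allylation: BF3 ionises the tertiary allylic alcohol to the dimethylallyl cation, which is taken at its primary terminus by C5 of ring A (para to 2-OH, ortho to 4-OH, far less crowded than C3 between the two oxygens), the short time avoids chroman formation, and the minor 3-prenyl isomer is removed by chromatography.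

**Step 3**
Reactants: 3 4-hydroxy-3-(3-methylbut-2-en-1-yl)benzaldehyde; 6 1-[2,4-dihydroxy-5-(3-methylbut-2-en-1-yl)phenyl]ethan-1-one
Product: 7 (E)-1-[2,4-dihydroxy-5-prenylphenyl]-3-[4-hydroxy-3-prenylphenyl]prop-2-en-1-one
Conditions: KOH (60% aq, 12 equiv), EtOH, N2, 25 °C, 60 h; then 1 M HCl, 0 °C, to pH 5
Reagents that add atoms: none
Why: Claisen–Schmidt (crossed aldol) condensation: only the methyl ketone can enolise and only the aldehyde can accept, E1cB loss of water gives the conjugated (E)-enone as the thermodynamic product, and the prenyl groups are inert to hydroxide.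

**Step 4**
Reactants: 7 (E)-diprenyl-trihydroxychalcone
Product: 8 (E)-1-[2,4-bis(tert-butyldimethylsilyloxy)-5-prenylphenyl]-3-[4-(tert-butyldimethylsilyloxy)-3-prenylphenyl]prop-2-en-1-one
Conditions: TBSOTf (3.6 equiv), 2,6-lutidine (5 equiv), CH2Cl2, 0 °C to rt
Reagents that add atoms: tert-butyldimethylsilyl trifluoromethanesulfonate (TBSOTf), CC(C)(C)[Si](C)(C)OS(=O)(=O)C(F)(F)F
Why: O-Silylation with a silyl triflate and a hindered pyridine base is reactive enough to cap even the chelated 2'-OH, it removes the three acidic protons that would quench the copper enolate of step 5, and the bulky TBS groups stay out of the silyl transfers of that step, whereas smaller aryl silyl ethers would hand their silicon to the copper alkoxide and stop the chain.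

**Step 5**
Reactants: 8 tris-TBS (E)-chalcone
Product: 11 (R)-kanzonol Y, via silyl enol ether 9 (not isolated), via siloxy ketone 10 (not isolated)
Conditions: Cu(OAc)2 (5 mol %), DTBM-SEGPHOS (5.5 mol %, enantiomer giving the (R)-siloxy ketone), (EtO)2MeSiH (1.1 equiv), toluene, 0 °C, 2 h; then (±)-trans-2-(phenylsulfonyl)-3-phenyloxaziridine (1.3 equiv), −40 °C, 12 h; then Et3N·3HF (6 equiv), THF, 0 °C to rt, 12 h
Reagents that add atoms: 2-(phenylsulfonyl)-3-phenyloxaziridine, O=S(=O)(c1ccccc1)N1OC1c1ccccc1 (gives the C-alpha oxygen); diethoxymethylsilane, CCO[SiH](C)OCC (silicon only in 9 and 10, hydrogen only in 11)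
Why: Proposed new method: a one-catalyst relay that amounts to an enantioselective anti-Michael hydration of an enone; (a) L*CuH delivers hydride to C-beta of the s-cis enone and the copper enolate is silylated by the silane, giving (Z)-silyl enol ether 9 and using up all Si–H before any oxidant is present, so neither the oxaziridine nor the product ketone ever meets hydride; (b) the residual chiral monovalent copper enolate attacks the oxaziridine oxygen in an SN2-type O-transfer on the Re face of C-alpha, the face left open by the DTBM-aryl quadrants, which forms the C-alpha–O bond and sets the (R) centre, the hemiaminal collapses to sulfonimine plus L*Cu alkoxide, and this more basic alkoxide takes the small alkoxysilyl group from the next molecule of 9, releasing 10 and regenerating the chiral enolate; (c) slightly acidic fluoride cleaves all four Si–O bonds without racemisation; the oxaziridine reacts with the enolate but not with the two electron-rich prenyl alkenes, which rule out peracid, dioxirane or OsO4 oxidations; the closest known reaction types are CuH-catalysed 1,4-hydrosilylation and reductive aldol reaction of enones, chiral copper-enolate aldol catalysis started from silyl enol ethers, Davis oxidation of alkali enolates, Lewis-acid-catalysed asymmetric hydroxylation of beta-keto esters with racemic oxaziridines, and the racemic Mn(dpm)3/PhSiH3/O2 reductive alpha-hydroxylation of enones.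

**Compound list**
1 | 4-hydroxybenzaldehyde | O=Cc1ccc(O)cc1 | starting material
2 | prenyl bromide (1-bromo-3-methylbut-2-ene) | CC(C)=CCBr | starting material
3 | 4-hydroxy-3-(3-methylbut-2-en-1-yl)benzaldehyde | CC(C)=CCc1cc(C=O)ccc1O | intermediate
4 | 2,4-dihydroxyacetophenone | CC(=O)c1ccc(O)cc1O | starting material
5 | 2-methylbut-3-en-2-ol | CC(C)(O)C=C | starting material
6 | 1-[2,4-dihydroxy-5-(3-methylbut-2-en-1-yl)phenyl]ethan-1-one | CC(=O)c1cc(CC=C(C)C)c(O)cc1O | intermediate
7 | (E)-1-[2,4-dihydroxy-5-prenylphenyl]-3-[4-hydroxy-3-prenylphenyl]prop-2-en-1-one | CC(C)=CCc1cc(/C=C/C(=O)c2cc(CC=C(C)C)c(O)cc2O)ccc1O | intermediate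
8 | tris-TBS ether of 7, (E) | CC(C)=CCc1cc(/C=C/C(=O)c2cc(CC=C(C)C)c(O[Si](C)(C)C(C)(C)C)cc2O[Si](C)(C)C(C)(C)C)ccc1O[Si](C)(C)C(C)(C)C | intermediate
9 | (Z)-1-[2,4-bis(TBSO)-5-prenylphenyl]-1-[diethoxy(methyl)silyloxy]-3-[4-(TBSO)-3-prenylphenyl]prop-1-ene | CC(C)=CCc1cc(C/C=C(\O[Si](C)(OCC)OCC)c2cc(CC=C(C)C)c(O[Si](C)(C)C(C)(C)C)cc2O[Si](C)(C)C(C)(C)C)ccc1O[Si](C)(C)C(C)(C)C | intermediate
10 | (R)-1-[2,4-bis(TBSO)-5-prenylphenyl]-2-[diethoxy(methyl)silyloxy]-3-[4-(TBSO)-3-prenylphenyl]propan-1-one | CC(C)=CCc1cc(C[C@@H](O[Si](C)(OCC)OCC)C(=O)c2cc(CC=C(C)C)c(O[Si](C)(C)C(C)(C)C)cc2O[Si](C)(C)C(C)(C)C)ccc1O[Si](C)(C)C(C)(C)C | intermediate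
11 | (R)-kanzonol Y, (R)-1-[2,4-dihydroxy-5-prenylphenyl]-2-hydroxy-3-[4-hydroxy-3-prenylphenyl]propan-1-one | CC(C)=CCc1cc(C[C@@H](O)C(=O)c2cc(CC=C(C)C)c(O)cc2O)ccc1O | target

**Total step count:** 5.
**Longest linear sequence:** 4 (4 → 6 → 7 → 8 → 11, or 1 → 3 → 7 → 8 → 11).

**Three steps most likely to fail**

Risk 1, step 5 (the new reaction).
- **Failure modes:** The oxaziridine may oxidise the phosphine or enter single-electron chemistry with monovalent copper. The silyl transfer from 9 to the hindered copper alkoxide may stall. The sulfonimine may capture the enolate in an imino-aldol reaction. The ee may be low.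
- **Fallback:** This uses known chemistry and relies on reagent control at a preformed alkali enolate instead of catalyst control. It sets out from 8.
  - CuH conjugate reduction with a proton source (Cu(OAc)2, 1,2-bis(diphenylphosphino)benzene, polymethylhydrosiloxane, t-BuOH, toluene, rt) gives the tris-TBS dihydrochalcone F1.
  - NaN(SiMe3)2 in THF at −78 °C converts it into the sodium (Z)-enolate F2.
  - The enolate is hydroxylated at −78 °C with (−)-[(8,8-dichlorocamphoryl)sulfonyl]oxaziridine and quenched with NH4Cl to give the tris-TBS (R)-alpha-hydroxy ketone F3. This is a Davis asymmetric enolate hydroxylation. The (+)-reagent gives (S)-alcohols from (Z)-enolates of aryl alkyl ketones, so the (−)-reagent is taken for (R).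
  - Et3N·3HF in THF brings the sequence back to the route at 11.

Risk 2, step 2.
- **Failure modes:** C5/C3 selectivity may be modest, and over-prenylation or acid-induced chroman formation may occur.
- **Fallback:** This is O-alkylation followed by rearrangement instead of direct Friedel–Crafts attack. It sets out from 4.
  - Alkylation with 2 (K2CO3, acetone, reflux) touches only the non-chelated 4-OH and gives 2-hydroxy-4-(prenyloxy)acetophenone F4.
  - A clay-promoted [1,3]-shift of the prenyl group (montmorillonite K10 clay, Al2Si4O10(OH)2·nH2O, CH2Cl2, 0 °C to rt) moves it to the less hindered ortho carbon C5. The sequence comes back to the route at 6.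

Risk 3, step 3.
- **Failure modes:** Condensation between a dianionic ketone and an anionic, poorly electrophilic aldehyde is slow and may stop at low conversion.
- **Fallback:** The acidic para-phenols are masked so the aldol runs on far less charged partners. It sets out from 6 and 3.
  - MOMCl and i-Pr2NEt in CH2Cl2 convert 6 into 2-hydroxy-4-(methoxymethoxy)-5-prenylacetophenone F5.
  - The same conditions convert 3 into 4-(methoxymethoxy)-3-prenylbenzaldehyde F6.
  - KOH in EtOH at rt condenses them to the bis-MOM (E)-chalcone F7.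
  - 3 M HCl in MeOH at 40 °C removes both acetals. The sequence comes back to the route at 7.

**Further compounds**
F1 | step 5 | 1-[2,4-bis(TBSO)-5-prenylphenyl]-3-[4-(TBSO)-3-prenylphenyl]propan-1-one | CC(C)=CCc1cc(CCC(=O)c2cc(CC=C(C)C)c(O[Si](C)(C)C(C)(C)C)cc2O[Si](C)(C)C(C)(C)C)ccc1O[Si](C)(C)C(C)(C)C
F2 | step 5 | sodium (Z)-enolate of F1 | CC(C)=CCc1cc(C/C=C(\[O-])c2cc(CC=C(C)C)c(O[Si](C)(C)C(C)(C)C)cc2O[Si](C)(C)C(C)(C)C)ccc1O[Si](C)(C)C(C)(C)C.[Na+]
F3 | step 5 | (R)-1-[2,4-bis(TBSO)-5-prenylphenyl]-2-hydroxy-3-[4-(TBSO)-3-prenylphenyl]propan-1-one | CC(C)=CCc1cc(C[C@@H](O)C(=O)c2cc(CC=C(C)C)c(O[Si](C)(C)C(C)(C)C)cc2O[Si](C)(C)C(C)(C)C)ccc1O[Si](C)(C)C(C)(C)C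
F4 | step 2 | 1-[2-hydroxy-4-(3-methylbut-2-en-1-yloxy)phenyl]ethan-1-one | CC(=O)c1ccc(OCC=C(C)C)cc1O
F5 | step 3 | 1-[2-hydroxy-4-(methoxymethoxy)-5-(3-methylbut-2-en-1-yl)phenyl]ethan-1-one | CC(=O)c1cc(CC=C(C)C)c(OCOC)cc1O
F6 | step 3 | 4-(methoxymethoxy)-3-(3-methylbut-2-en-1-yl)benzaldehyde | CC(C)=CCc1cc(C=O)ccc1OCOC
F7 | step 3 | (E)-1-[2-hydroxy-4-(methoxymethoxy)-5-prenylphenyl]-3-[4-(methoxymethoxy)-3-prenylphenyl]prop-2-en-1-one | CC(C)=CCc1cc(/C=C/C(=O)c2cc(CC=C(C)C)c(OCOC)cc2O)ccc1OCOC
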